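**Plan**

1. Rings: A pyrrolidine, B azepane, C cyclopentane, D hydroxy-γ-lactone fused to ring C, E methyl-γ-butyrolactone on ring A. Retrosynthetic cuts, in order: the ring D C–O bond at the ring C methylene; the ring A–ring E C–C bond; the N–CH2 bond of ring B; the C–N and C–CH2 bonds at the aza-quaternary carbon; the ring C–side-chain C–C bond.
2. Forward: ring C comes from cyclopentane-1,3-dione (C-alkylation, ethyl transposition) and the pyruvate side chain is added by aldol. Ring A then closes as a spirolactam after carboazidation of an exocyclic methylene, ring B by lactam N-alkylation, ring E is joined by a reductive vinylogous Mannich reaction, and ring D closes last.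
3. Stereochemistry: a CBS reduction sets the absolute sense and a hydroxyl-directed hydrogenation the cis ethyl/chlorobutyl pair; the enolsilane face and a chiral copper bis(oxazoline) catalyst set the two side-chain centres. Azide transfer anti to the side chain sets the aza-quaternary carbon, iminium addition and butenolide hydrogenation set the three centres of rings A and E, and the lactonisation sets the last one.
4. Enabling feature: the ring D oxygen sits on the ring C CH2 carbon between the ethyl-bearing carbon and the side-chain-bearing carbon. That carbon is gamma to the carboxyl carbon of the open α-acetoxy acid and has a hydrogen cis to the side chain; the only other gamma carbon is the fully substituted aza-quaternary carbon.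

Key step: step 17

Remark: benzyl pyruvate is used as the pyruvate ester so that the ester is cleaved in the hydrogenation that also saturates ring E; it, 4-chlorobutanal and 3-methylfuran-2(5H)-one are taken as purchasable.

**Route**

Step 1
Reactants: 1 cyclopentane-1,3-dione; 2 4-chlorobutanal
Product: 4 2-(4-chlorobutyl)cyclopentane-1,3-dione, via alkylidene dione 3 (not isolated)
Conditions: diethyl 2,6-dimethyl-1,4-dihydropyridine-3,5-dicarboxylate (1 equiv), L-proline (10 mol%), CH2Cl2, rt
Reagents that add atoms: none
Why: Proline-catalysed Knoevenagel condensation gives the alkylidene dione, which the dihydropyridine reduces at once by conjugate hydride transfer (three-component reductive alkylation), so clean C-monoalkylation is expected.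

Step 2
Reactants: 4 2-(4-chlorobutyl)cyclopentane-1,3-dione
Product: 5 2-(4-chlorobutyl)-3-(2-methylpropoxy)cyclopent-2-en-1-one
Conditions: i-BuOH, TsOH (cat.), toluene, reflux with azeotropic removal of water
Reagents that add atoms: 2-methylpropan-1-ol, CC(C)CO
Why: Acid-catalysed O-alkylation of the enolised 1,3-dione gives the vinylogous ester needed for the carbonyl transposition.

Step 3
Reactants: 5 2-(4-chlorobutyl)-3-(2-methylpropoxy)cyclopent-2-en-1-one
Product: 7 2-(4-chlorobutyl)-3-ethylcyclopent-2-en-1-one, via tertiary carbinol 6 (not isolated)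
Conditions: EtMgBr, THF, 0 °C; then 1 M HCl, rt
Reagents that add atoms: ethylmagnesium bromide, CC[Mg]Br
Why: 1,2-Addition to the vinylogous ester followed by acid hydrolysis with loss of water and isobutanol (Stork–Danheiser transposition) places the ethyl group on the β-carbon of the enone.

Step 4
Reactants: 7 2-(4-chlorobutyl)-3-ethylcyclopent-2-en-1-one
Product: 8 (1R)-2-(4-chlorobutyl)-3-ethylcyclopent-2-en-1-ol
Conditions: (S)-2-methyl-CBS-oxazaborolidine (10 mol%), BH3·THF, THF, −20 °C
Reagents that add atoms: none
Why: Corey–Bakshi–Shibata reduction, in which the substituted alkenyl side acts as the large group, so the (S)-oxazaborolidine should give the (R)-allylic alcohol by analogy with aryl alkyl ketones.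

Step 5
Reactants: 8 (1R)-2-(4-chlorobutyl)-3-ethylcyclopent-2-en-1-ol
Product: 9 (1R,2R,3R)-2-(4-chlorobutyl)-3-ethylcyclopentan-1-ol
Conditions: H2 (1–4 atm), [Ir(cod)(PCy3)(py)]PF6 (5 mol%), CH2Cl2, rt
Reagents that add atoms: none
Why: Hydroxyl-directed homogeneous hydrogenation: the cationic iridium catalyst binds the carbinol oxygen and adds both hydrogens to the tetrasubstituted alkene on the hydroxyl face, so the ethyl and chlorobutyl groups end up cis to each other and trans to OH, both new centres being set by the carbinol centre.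

Step 6
Reactants: 9 (1R,2R,3R)-2-(4-chlorobutyl)-3-ethylcyclopentan-1-ol
Product: 10 (2R,3R)-2-(4-chlorobutyl)-3-ethylcyclopentan-1-one
Conditions: 1,1,1-triacetoxy-1,2-benziodoxol-3(1H)-one (DMP), NaHCO3, CH2Cl2, 0 °C → rt
Reagents that add atoms: none
Why: Buffered periodinane oxidation is neutral and fast, so the cis ketone should form without epimerisation of its α-centre.

Step 7
Reactants: 10 (2R,3R)-2-(4-chlorobutyl)-3-ethylcyclopentan-1-one
Product: 11 {[(4R,5R)-5-(4-chlorobutyl)-4-ethylcyclopent-1-en-1-yl]oxy}trimethylsilane
Conditions: LiN(i-Pr)2, THF, −78 °C; then Me3SiCl, Et3N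
Reagents that add atoms: chlorotrimethylsilane, C[Si](C)(C)Cl
Why: Kinetic deprotonation by the hindered amide base removes a proton from the unsubstituted α-CH2, and silylation traps that enolate, so the labile substituted α-centre is not touched.

Step 8
Reactants: 11 {[(4R,5R)-5-(4-chlorobutyl)-4-ethylcyclopent-1-en-1-yl]oxy}trimethylsilane; 12 benzyl pyruvate
Product: 14 benzyl (2S)-2-[(1S,3R,4R)-3-(4-chlorobutyl)-4-ethyl-2-oxocyclopentyl]-2-hydroxypropanoate, via trimethylsilyl ether 13 (not isolated)
Conditions: Cu(OTf)2/(S,S)-2,2'-isopropylidenebis(4-tert-butyl-2-oxazoline) (10 mol%), THF, −78 °C; then 1 M HCl, THF, 0 °C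
Reagents that add atoms: none
Why: Catalytic enantioselective Mukaiyama aldol addition to a chelated pyruvate ester: the (S,S)-ligand exposes the si face of the keto group, which gives the (S)-carbinol, while the enolsilane reacts on the ring face away from the chlorobutyl and ethyl groups, which puts the side chain trans to both, and dilute acid removes the transferred silyl group.

Step 9
Reactants: 14 benzyl (2S)-2-[(1S,3R,4R)-3-(4-chlorobutyl)-4-ethyl-2-oxocyclopentyl]-2-hydroxypropanoate
Product: 15 benzyl (2S)-2-[(1R,3R,4R)-3-(4-chlorobutyl)-4-ethyl-2-methylidenecyclopentyl]-2-hydroxypropanoate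
Conditions: Zn, CH2Br2, TiCl4, THF/CH2Cl2, 0 °C → rt
Reagents that add atoms: dibromomethane, BrCBr
Why: Takai–Lombardo methylenation: the non-basic zinc/titanium methylene reagent olefinates hindered enolisable ketones in preference to esters, so neither α-centre should epimerise and retro-aldol cleavage is avoided.

Step 10
Reactants: 15 benzyl (2S)-2-[(1R,3R,4R)-3-(4-chlorobutyl)-4-ethyl-2-methylidenecyclopentyl]-2-hydroxypropanoate
Product: 16 benzyl (2S)-2-[(1R,2R,3R,4R)-2-azido-3-(4-chlorobutyl)-2-(3-ethoxy-3-oxopropyl)-4-ethylcyclopentyl]-2-hydroxypropanoate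
Conditions: ICH2CO2Et, PhSO2N3, Bu3SnSnBu3, di-tert-butyl hyponitrite (cat.), benzene, 80 °C
Reagents that add atoms: ethyl iodoacetate, CCOC(=O)CI; benzenesulfonyl azide, [N-]=[N+]=NS(=O)(=O)c1ccccc1
Why: Radical carboazidation: the electrophilic ester-substituted radical adds to the CH2 terminus, and the tertiary ring radical takes azide from the sulfonyl azide on the face anti to the fully substituted carbinol carbon on the neighbouring ring carbon, which places nitrogen cis to the chlorobutyl chain and the new carbon arm cis to the side chain.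

Step 11
Reactants: 16 benzyl (2S)-2-[(1R,2R,3R,4R)-2-azido-3-(4-chlorobutyl)-2-(3-ethoxy-3-oxopropyl)-4-ethylcyclopentyl]-2-hydroxypropanoate
Product: 19 benzyl (2S)-2-[(5R,6R,7R,9R)-6-(4-chlorobutyl)-7-ethyl-2-oxo-1-azaspiro[4.4]nonan-9-yl]-2-hydroxypropanoate, via iminophosphorane 17 (not isolated), via amino diester 18 (not isolated)
Conditions: PMe3, THF/H2O, rt; then toluene, 80 °C
Reagents that add atoms: none
Why: Staudinger reduction gives the primary amine, which closes the five-membered spirolactam (ring A) on the ethyl ester; the benzyl ester is spared because attack there would need a trans-fused bicyclo[3.3.0] lactam.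

Step 12
Reactants: 19 benzyl (2S)-2-[(5R,6R,7R,9R)-6-(4-chlorobutyl)-7-ethyl-2-oxo-1-azaspiro[4.4]nonan-9-yl]-2-hydroxypropanoate
Product: 20 tricyclic lactam benzyl ester (ring A as pyrrolidin-2-one; ring B cis-fused to ring C; hydroxy ester side chain trans to nitrogen)
Conditions: NaH (1.1 equiv), Bu4NI (cat.), DMF, 0 → 50 °C
Reagents that add atoms: none
Why: Intramolecular N-alkylation of the lactam anion (7-exo-tet, helped by iodide exchange) closes ring B, a closure open only to the isomer with nitrogen and the chlorobutyl chain cis on ring C, and the lactam N–H is deprotonated in preference to the tertiary alcohol.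

Step 13
Reactants: 21 3-methylfuran-2(5H)-one
Product: 22 3-methyl-2-(triisopropylsilyloxy)furan
Conditions: i-Pr3SiOTf, Et3N, CH2Cl2, 0 °C
Reagents that add atoms: triisopropylsilyl trifluoromethanesulfonate, CC(C)[Si](OS(=O)(=O)C(F)(F)F)(C(C)C)C(C)C
Why: Soft enolisation of the butenolide and O-silylation give the 2-silyloxyfuran, the dienolate equivalent for the vinylogous Mannich reaction.

Step 14
Reactants: 20 tricyclic lactam benzyl ester; 22 3-methyl-2-(triisopropylsilyloxy)furan
Product: 25 butenolide adduct (the lactam carbon of 20 is now the ring A CH carrying a 4-methyl-5-oxo-2,5-dihydrofuran-2-yl group; both new centres as in the target), via silyl hemiaminal 23 (not isolated), via iminium nitrobenzoate 24 (not isolated)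
Conditions: IrCl(CO)(PPh3)2 (2 mol%), (Me2HSi)2O, toluene, rt; then 22, 2-nitrobenzoic acid, MeCN, 0 °C → rt
Reagents that add atoms: none
Why: Reductive vinylogous Mannich reaction: iridium-catalysed hydrosilylation reduces only the tertiary lactam to the N,O-silyl acetal, the acid ionises it to the iminium ion, and the silyloxyfuran adds through its C-5 on the ring A face away from the carbinol-bearing carbon of ring C, with the relative configuration of the two new centres usual for silyloxyfuran additions to cyclic iminium ions.

Step 15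
Reactants: 25 butenolide adduct
Product: 26 tetracyclic amino hydroxy acid (rings A, B, C and E; free tertiary alcohol and free carboxylic acid; ring E methyl cis to the ring A substituent)
Conditions: H2 (1 atm), 10% Pd/C, MeOH, rt
Reagents that add atoms: none
Why: Heterogeneous hydrogenation adds hydrogen to the butenolide on the face opposite its ring A substituent, which gives the cis methyl lactone, and the same conditions cleave the benzyl ester by hydrogenolysis.

Step 16
Reactants: 26 tetracyclic amino hydroxy acid
Product: 28 tetracyclic amino α-acetoxy acid, via mixed anhydride 27 (not isolated)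
Conditions: Ac2O, DMAP (cat.), pyridine, 40 °C; then H2O/THF, rt
Reagents that add atoms: acetic anhydride, CC(=O)OC(C)=O
Why: Acylation of the tertiary alcohol under nucleophilic catalysis, carried out after ring E is saturated so that no base-labile butenolide is present, with water hydrolysing the mixed anhydride formed at the carboxyl group.

Step 17
Reactants: 28 tetracyclic amino α-acetoxy acid
Product: 31 O-acetyl derivative of the target, via ammonium tetrafluoroborate 29 (not isolated), via lactone tetrafluoroborate 30 (not isolated)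
Conditions: HBF4 (48% aq., 1.1 equiv), (CF3)2CHOH; then (S,S)-Mn(pdp)(OTf)2 (5 mol%), 50% aq. H2O2 (slow addition), 0 °C; aq. NaHCO3 work-up
Reagents that add atoms: none
Why: The acid of 29 coordinates to manganese as carboxylate; heterolysis of the Mn–OOH unit, assisted by the fluorinated alcohol, gives an electrophilic high-valent manganese–oxo carboxylate that removes a hydrogen atom from the ring C methylene through a seven-membered transition state, and the carbon radical recombines with the carboxylate oxygen to form the C–O bond. The closest known reaction type is the carboxylic-acid-directed γ-lactonisation of unactivated methylene C–H bonds with manganese aminopyridine catalysts and H2O2. Ring D closes as a five-membered lactone by C–O bond formation from the tethered carboxylate oxygen to the γ-carbon, and only the cis-fused bicyclo[3.3.0] junction is geometrically reachable. Because the oxidant is held on the side chain, it can reach only the methylene hydrogen on the same ring face, so the side-chain-bearing ring carbon fixes the configuration of the new oxygen-bearing centre. The step needs site selectivity over all other C–H bonds and the amine: the second γ-carbon is the fully substituted aza-quaternary carbon, the tertiary C–H at the ethyl-bearing carbon is δ, the tetrafluoroborate salt masks nitrogen and deactivates the C–H bonds near it, and the acetate prevents oxidative decarboxylation of an α-hydroxy acid.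

Step 18
Reactants: 31 O-acetyl derivative of the target
Product: 32 target CNP0260919.4
Conditions: K2CO3 (0.2 equiv), MeOH, 0 °C → rt; then 1 M HCl to pH 2; aq. NaHCO3
Reagents that add atoms: none
Why: Base-catalysed transesterification removes the tertiary acetate, and the acid treatment re-closes any γ-hydroxy ester formed by competing lactone methanolysis, so both five-membered lactones are restored.

**Compound list**

1 | cyclopentane-1,3-dione | O=C1CCC(=O)C1 | starting material
2 | 4-chlorobutanal | O=CCCCCl | starting material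
3 | 2-(4-chlorobutylidene)cyclopentane-1,3-dione (formed in situ) | O=C1CCC(=O)C1=CCCCCl | intermediate
4 | 2-(4-chlorobutyl)cyclopentane-1,3-dione | O=C1CCC(=O)C1CCCCCl | intermediate
5 | 2-(4-chlorobutyl)-3-(2-methylpropoxy)cyclopent-2-en-1-one | CC(C)COC1=C(CCCCCl)C(=O)CC1 | intermediate
6 | 2-(4-chlorobutyl)-1-ethyl-3-(2-methylpropoxy)cyclopent-2-en-1-ol (racemic; formed in situ as its magnesium alkoxide) | CCC1(O)CCC(OCC(C)C)=C1CCCCCl | intermediate
7 | 2-(4-chlorobutyl)-3-ethylcyclopent-2-en-1-one | CCC1=C(CCCCCl)C(=O)CC1 | intermediate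
8 | (1R)-2-(4-chlorobutyl)-3-ethylcyclopent-2-en-1-ol | CCC1=C(CCCCCl)[C@H](O)CC1 | intermediate
9 | (1R,2R,3R)-2-(4-chlorobutyl)-3-ethylcyclopentan-1-ol (alkyl groups cis, OH trans to both) | CC[C@@H]1CC[C@@H](O)[C@@H]1CCCCCl | intermediate
10 | (2R,3R)-2-(4-chlorobutyl)-3-ethylcyclopentan-1-one (cis) | CC[C@@H]1CCC(=O)[C@@H]1CCCCCl | intermediate
11 | {[(4R,5R)-5-(4-chlorobutyl)-4-ethylcyclopent-1-en-1-yl]oxy}trimethylsilane | CC[C@@H]1CC=C(O[Si](C)(C)C)[C@@H]1CCCCCl | intermediate
12 | benzyl pyruvate (benzyl 2-oxopropanoate) | CC(=O)C(=O)OCc1ccccc1 | starting material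
13 | trimethylsilyl ether of 14 (formed in situ) | CC[C@@H]1C[C@@H]([C@](C)(O[Si](C)(C)C)C(=O)OCc2ccccc2)C(=O)[C@@H]1CCCCCl | intermediate
14 | benzyl (2S)-2-[(1S,3R,4R)-3-(4-chlorobutyl)-4-ethyl-2-oxocyclopentyl]-2-hydroxypropanoate | CC[C@@H]1C[C@@H]([C@](C)(O)C(=O)OCc2ccccc2)C(=O)[C@@H]1CCCCCl | intermediate
15 | benzyl (2S)-2-[(1R,3R,4R)-3-(4-chlorobutyl)-4-ethyl-2-methylidenecyclopentyl]-2-hydroxypropanoate | CC[C@@H]1C[C@@H]([C@](C)(O)C(=O)OCc2ccccc2)C(=C)[C@@H]1CCCCCl | intermediate
16 | benzyl (2S)-2-[(1R,2R,3R,4R)-2-azido-3-(4-chlorobutyl)-2-(3-ethoxy-3-oxopropyl)-4-ethylcyclopentyl]-2-hydroxypropanoate (azide cis to chlorobutyl, trans to side chain) | CC[C@@H]1C[C@@H]([C@](C)(O)C(=O)OCc2ccccc2)[C@@](N=[N+]=[N-])(CCC(=O)OCC)[C@@H]1CCCCCl | intermediate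
17 | trimethyliminophosphorane of 18 (formed in situ) | CC[C@@H]1C[C@@H]([C@](C)(O)C(=O)OCc2ccccc2)[C@@](N=P(C)(C)C)(CCC(=O)OCC)[C@@H]1CCCCCl | intermediate
18 | amino diester: 16 with NH2 in place of N3 (formed in situ) | CC[C@@H]1C[C@@H]([C@](C)(O)C(=O)OCc2ccccc2)[C@@](N)(CCC(=O)OCC)[C@@H]1CCCCCl | intermediate
19 | benzyl (2S)-2-[(5R,6R,7R,9R)-6-(4-chlorobutyl)-7-ethyl-2-oxo-1-azaspiro[4.4]nonan-9-yl]-2-hydroxypropanoate (spirolactam; N cis to chlorobutyl) | CC[C@@H]1C[C@@H]([C@](C)(O)C(=O)OCc2ccccc2)[C@@]2(CCC(=O)N2)[C@@H]1CCCCCl | intermediate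
20 | tricyclic lactam benzyl ester: ring A pyrrolidin-2-one, ring B azepane cis-fused to ring C, ethyl cis to the ring B CH2 on ring C, (2S)-hydroxy ester side chain trans to N | CC[C@@H]1C[C@@H]([C@](C)(O)C(=O)OCc2ccccc2)[C@]23CCC(=O)N2CCCC[C@H]13 | intermediate
21 | 3-methylfuran-2(5H)-one | CC1=CCOC1=O | starting material
22 | 3-methyl-2-(triisopropylsilyloxy)furan | Cc1ccoc1O[Si](C(C)C)(C(C)C)C(C)C | intermediate
23 | N,O-silyl hemiaminal of 20 (lactam C=O reduced to CH–OSiMe2OSiHMe2; formed in situ; hemiaminal centre undefined) | CC[C@@H]1C[C@@H]([C@](C)(O)C(=O)OCc2ccccc2)[C@]23CCC(O[Si](C)(C)O[SiH](C)C)N2CCCC[C@H]13 | intermediate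
24 | bicyclic iminium 2-nitrobenzoate from 23 (formed in situ) | CC[C@@H]1C[C@@H]([C@](C)(O)C(=O)OCc2ccccc2)[C@]23CCC=[N+]2CCCC[C@H]13.[O-]C(=O)c1ccccc1[N+](=O)[O-] | intermediate
25 | butenolide adduct: tricyclic amine benzyl ester with a 4-methyl-5-oxo-2,5-dihydrofuran-2-yl group on the ring A carbon next to N; both new centres as in the target | CC[C@@H]1C[C@@H]([C@](C)(O)C(=O)OCc2ccccc2)[C@]23CC[C@@H]([C@@H]4C=C(C)C(=O)O4)N2CCCC[C@H]13 | intermediate
26 | tetracyclic amino hydroxy acid: rings A, B, C, E complete; (2S)-2-hydroxypropanoic acid side chain; ring E methyl cis to ring A | CC[C@@H]1C[C@@H]([C@](C)(O)C(=O)O)[C@]23CC[C@@H]([C@@H]4C[C@H](C)C(=O)O4)N2CCCC[C@H]13 | intermediate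
27 | acetic mixed anhydride of 28 (formed in situ) | CC[C@@H]1C[C@@H]([C@](C)(OC(C)=O)C(=O)OC(C)=O)[C@]23CC[C@@H]([C@@H]4C[C@H](C)C(=O)O4)N2CCCC[C@H]13 | intermediate
28 | tetracyclic amino α-acetoxy acid (ring C CH2 not yet oxygenated) | CC[C@@H]1C[C@@H]([C@](C)(OC(C)=O)C(=O)O)[C@]23CC[C@@H]([C@@H]4C[C@H](C)C(=O)O4)N2CCCC[C@H]13 | intermediate
29 | ammonium tetrafluoroborate of 28 (formed in situ) | CC[C@@H]1C[C@@H]([C@](C)(OC(C)=O)C(=O)O)[C@]23CC[C@@H]([C@@H]4C[C@H](C)C(=O)O4)[NH+]2CCCC[C@H]13.F[B-](F)(F)F | intermediate
30 | ammonium tetrafluoroborate of 31 (formed in situ) | CC[C@@H]1[C@H]2OC(=O)[C@@](C)(OC(C)=O)[C@H]2[C@]23CC[C@@H]([C@@H]4C[C@H](C)C(=O)O4)[NH+]2CCCC[C@H]13.F[B-](F)(F)F | intermediate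
31 | O-acetyl derivative of the target (ring D closed, cis-fused to ring C) | CC[C@@H]1[C@H]2OC(=O)[C@@](C)(OC(C)=O)[C@H]2[C@]23CC[C@@H]([C@@H]4C[C@H](C)C(=O)O4)N2CCCC[C@H]13 | intermediate
32 | CNP0260919.4 | CC[C@@H]1[C@H]2OC(=O)[C@@](C)(O)[C@H]2[C@]23CC[C@@H]([C@@H]4C[C@H](C)C(=O)O4)N2CCCC[C@H]13 | target

**Step count and risks**

Total step count: 18. Longest linear sequence: 17 steps (steps 1–12 and 14–18; step 13 is a one-step branch).

Steps most likely to fail:

1. Step 17. What may go wrong: hydrogen abstraction at the ring C methylene is outrun by oxidation at other C–H bonds or by decarboxylation of the manganese-bound acid. Fallback, setting out from 28 and returning at 31: the same C–O bond is made by a nitrogen-radical relay. 28 is activated with carbonyldiimidazole and treated with ammonia to give the primary amide F1. PhI(OAc)2 and I2 under visible light, with CF3CO2H present to keep the amine protonated, generate the amidyl radical, which abstracts the same γ-hydrogen through a six-membered transition state. The oxidised γ-carbon is captured by the amide oxygen to give the cis-fused iminolactone F2, and aqueous acid hydrolyses it to 31.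

2. Step 14. What may go wrong: poor facial selectivity in the addition to the bicyclic iminium ion, because ring B partly covers the face on which the furan must arrive. Fallback, setting out from 19 and returning at 25: ring E is attached before ring B is closed, through an N-acyliminium ion. Boc2O and DMAP convert 19 into the N-Boc spirolactam F3. LiBHEt3 at −78 °C reduces the imide-type carbonyl to the hemiaminal F4, and BF3·OEt2 with 22 gives the N-Boc butenolide adduct F5. CF3CO2H removes the carbamate to give the secondary amine F6, and NaI/NaHCO3 in MeCN closes ring B by N-alkylation to give 25.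

3. Step 10. What may go wrong: slow or unselective azide transfer to the hindered tertiary radical (capture on the wrong ring face, or reduction and iodine transfer in its place). Fallback, setting out from 14 and returning at 20: nitrogen is brought in through ring B first and the carbon arm is added to a cyclic ketimine. NaN3 in DMF converts 14 into the azido ketone F7, and PPh3 (Staudinger reduction then intramolecular aza-Wittig reaction) closes the seven-membered cyclic imine F8. Allylzinc bromide first forms the zinc alkoxide of the tertiary alcohol, which chelates the imine nitrogen, and then adds to the C=N bond to give the cis-fused homoallylic amine F9. 9-BBN followed by NaBO3 gives the amino alcohol F10, and NPr4RuO4 with N-methylmorpholine N-oxide oxidises it through the cyclic hemiaminal to the lactam 20.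

**Further compounds**

F1 | step 17 | primary amide of 28 (CONH2 in place of CO2H) | CC[C@@H]1C[C@@H]([C@](C)(OC(C)=O)C(N)=O)[C@]23CC[C@@H]([C@@H]4C[C@H](C)C(=O)O4)N2CCCC[C@H]13
F2 | step 17 | iminolactone corresponding to 31 (C=NH in place of the ring D C=O) | CC[C@@H]1[C@H]2OC(=N)[C@@](C)(OC(C)=O)[C@H]2[C@]23CC[C@@H]([C@@H]4C[C@H](C)C(=O)O4)N2CCCC[C@H]13
F3 | step 14 | N-Boc derivative of spirolactam 19 | CC[C@@H]1C[C@@H]([C@](C)(O)C(=O)OCc2ccccc2)[C@@]2(CCC(=O)N2C(=O)OC(C)(C)C)[C@@H]1CCCCCl
F4 | step 14 | N-Boc hemiaminal from F3 (hemiaminal centre undefined) | CC[C@@H]1C[C@@H]([C@](C)(O)C(=O)OCc2ccccc2)[C@@]2(CCC(O)N2C(=O)OC(C)(C)C)[C@@H]1CCCCCl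
F5 | step 14 | N-Boc spiropyrrolidine carrying the butenolide on the carbon next to N, chlorobutyl chain still open | CC[C@@H]1C[C@@H]([C@](C)(O)C(=O)OCc2ccccc2)[C@@]2(CC[C@@H]([C@@H]3C=C(C)C(=O)O3)N2C(=O)OC(C)(C)C)[C@@H]1CCCCCl
F6 | step 14 | secondary amine from F5 after loss of Boc | CC[C@@H]1C[C@@H]([C@](C)(O)C(=O)OCc2ccccc2)[C@@]2(CC[C@@H]([C@@H]3C=C(C)C(=O)O3)N2)[C@@H]1CCCCCl
F7 | step 10 | azido ketone: 14 with N3 in place of Cl | CC[C@@H]1C[C@@H]([C@](C)(O)C(=O)OCc2ccccc2)C(=O)[C@@H]1CCCCN=[N+]=[N-]
F8 | step 10 | bicyclic seven-membered cyclic ketimine fused to ring C | CC[C@@H]1C[C@@H]([C@](C)(O)C(=O)OCc2ccccc2)C2=NCCCC[C@H]12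
F9 | step 10 | cis-fused azepane with allyl on the aza-quaternary carbon (allyl cis to the side chain) | CC[C@@H]1C[C@@H]([C@](C)(O)C(=O)OCc2ccccc2)[C@]2(CC=C)NCCCC[C@H]12
F10 | step 10 | amino alcohol from F9 (3-hydroxypropyl in place of allyl) | CC[C@@H]1C[C@@H]([C@](C)(O)C(=O)OCc2ccccc2)[C@]2(CCCO)NCCCC[C@H]12
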